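**Retrosynthetic overview**
- Last step: hydrogenolysis of four benzyl ethers on the fully assembled tetra-O-benzyl naphthol.
- Second naphthalene ring (formed last): aryl transfer from a ring-A boronic acid to the lactone carbonyl of a 3-(2-arylethyl)isocoumarin opens the pyranone to a 1,5-diketone, which closes by aldol condensation; the lactone oxygen is kept as the naphthol oxygen.
- Key disconnection: the lactone O2–C3 bond of the isocoumarin (the future C2–OH bond of the target), made together with C4–C4a by carboxylate-directed C–H/O–H annulation of 4-(benzyloxy)-3,5-dimethoxybenzoic acid with a terminal alkyne.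
- Alkyne: 3,4-bis(benzyloxy)benzyl chloride plus propargyl bromide (allenyl Grignard).
- Ring order: pyranone ring first, then the carbocyclic naphthalene ring; the three benzene rings are bought as benzyl-protected catalogue compounds.

Assumption: the SMILES has no stereodescriptor and the molecule has no stereocentre; the aryl–naphthyl axis is unspecified, so no stereocontrol is built in (if the axis is configurationally stable the material is racemic about it).

**Step 1**
Reactants: 1 3,4-bis(benzyloxy)benzyl chloride; 2 propargyl bromide (3-bromoprop-1-yne)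
Product: 4 4-[3,4-bis(benzyloxy)phenyl]but-1-yne, via allenylmagnesium bromide 3 (not isolated)
Conditions: 2, Mg, HgCl2 (1 mol%), Et2O, 0 °C; then 1, THF, 0 °C to reflux
Reagents that add atoms: none
Why: The allenyl Grignard attacks the benzylic chloride through its γ-carbon (SE2' propargylation, Grignard–benzyl halide coupling) to give the homopropargyl arene; no stereocentre is formed.

**Step 2**
Reactants: 4 4-[3,4-bis(benzyloxy)phenyl]but-1-yne; 5 4-(benzyloxy)-3,5-dimethoxybenzoic acid
Product: 6 6-(benzyloxy)-3-{2-[3,4-bis(benzyloxy)phenyl]ethyl}-5,7-dimethoxy-1H-isochromen-1-one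
Conditions: Co(hfacac)2 (20 mol%), Ce(SO4)2 (30 mol%), (TMS)2NH (1 equiv), O2 (1 atm), CF3CH2OH, 100 °C
Reagents that add atoms: none
Why: Carboxylate-directed cobalt-catalysed aerobic C–H/O–H alkyne annulation (a known class that accepts terminal alkynes): ortho C–H metalation (both ortho positions of 5 are equivalent), 1,2-insertion with the aryl group going to the CH terminus, then C–O reductive elimination forms the O2–C3 bond and closes the six-membered lactone.

**Step 3**
Reactants: 6 6-(benzyloxy)-3-{2-[3,4-bis(benzyloxy)phenyl]ethyl}-5,7-dimethoxy-1H-isochromen-1-one; 7 [4-(benzyloxy)-2-methoxyphenyl]boronic acid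
Product: 9 7-(benzyloxy)-4-[4-(benzyloxy)-2-methoxyphenyl]-3-[3,4-bis(benzyloxy)benzyl]-6,8-dimethoxynaphthalen-2-ol, via seco-diketone 8 (not isolated)
Conditions: Pd(IPr)(cinnamyl)Cl (5 mol%; IPr = 1,3-bis(2,6-diisopropylphenyl)imidazol-2-ylidene), K3PO4 (3 equiv), H2O (5 equiv), dioxane, 60 °C then 100 °C, under argon
Reagents that add atoms: none
Why: Proposed new method: ring-opening acyl Suzuki–Miyaura coupling of an enol lactone with in-flask aldol benzannulation. Zerovalent palladium carrying the bulky NHC inserts into the C1(acyl)–O2 bond of 6 (an aroyl ester locked s-trans, with an enolate leaving group of phenol-like quality). The acylpalladium enolate transmetalates with the arylboronate of 7 (the Pd–O enolate acting as internal base), and reductive elimination gives diaryl ketone 8 as its potassium enolate. Proton transfer to the distal α-CH2 lets it add to the new diaryl ketone (six-membered aldol), and dehydration/tautomerisation to the naphthol makes the sequence irreversible and regiochemically unambiguous. Closest known reactions: Pd–NHC-catalysed acyl Suzuki–Miyaura coupling of aryl esters through C(acyl)–O oxidative addition, and the base-induced recyclisation of 1-aryl-2-benzopyrylium salts (from isocoumarins and aryl Grignard reagents) to 2-naphthols. No stereocentre is formed.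

**Step 4**
Reactants: 9 7-(benzyloxy)-4-[4-(benzyloxy)-2-methoxyphenyl]-3-[3,4-bis(benzyloxy)benzyl]-6,8-dimethoxynaphthalen-2-ol
Product: 10 3-[(3,4-dihydroxyphenyl)methyl]-4-(4-hydroxy-2-methoxyphenyl)-6,8-dimethoxynaphthalene-2,7-diol (CNP0000244.0)
Conditions: H2 (1 atm), 10% Pd/C, THF/MeOH, rt; filtered and concentrated under argon
Reagents that add atoms: none
Why: Catalytic hydrogenolysis of the four aryl benzyl ethers; the methyl ethers, the diarylmethane C–C bonds and the naphthalene are inert at 1 atm, and no stereocentre is involved.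

**Compound list**
1 | 3,4-bis(benzyloxy)benzyl chloride | ClCc1ccc(OCc2ccccc2)c(OCc2ccccc2)c1 | starting material
2 | propargyl bromide (3-bromoprop-1-yne) | BrCC#C | starting material
3 | allenylmagnesium bromide | C=C=C[Mg]Br | intermediate
4 | 4-[3,4-bis(benzyloxy)phenyl]but-1-yne | C#CCCc1ccc(OCc2ccccc2)c(OCc2ccccc2)c1 | intermediate
5 | 4-(benzyloxy)-3,5-dimethoxybenzoic acid | COc1cc(C(=O)O)cc(OC)c1OCc1ccccc1 | starting material
6 | 6-(benzyloxy)-3-{2-[3,4-bis(benzyloxy)phenyl]ethyl}-5,7-dimethoxy-1H-isochromen-1-one | O=C1OC(CCc2ccc(OCc3ccccc3)c(OCc3ccccc3)c2)=Cc2c(OC)c(OCc3ccccc3)c(OC)cc12 | intermediate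
7 | [4-(benzyloxy)-2-methoxyphenyl]boronic acid | COc1cc(OCc2ccccc2)ccc1B(O)O | starting material
8 | seco-diketone: 1-{3-(benzyloxy)-6-[4-(benzyloxy)-2-methoxybenzoyl]-2,4-dimethoxyphenyl}-4-[3,4-bis(benzyloxy)phenyl]butan-2-one | O=C(Cc1c(OC)c(OCc2ccccc2)c(OC)cc1C(=O)c1ccc(OCc2ccccc2)cc1OC)CCc1ccc(OCc2ccccc2)c(OCc2ccccc2)c1 | intermediate
9 | 7-(benzyloxy)-4-[4-(benzyloxy)-2-methoxyphenyl]-3-[3,4-bis(benzyloxy)benzyl]-6,8-dimethoxynaphthalen-2-ol | COc1cc(OCc2ccccc2)ccc1-c1c(Cc2ccc(OCc3ccccc3)c(OCc3ccccc3)c2)c(O)cc2c(OC)c(OCc3ccccc3)c(OC)cc12 | intermediate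
10 | 3-[(3,4-dihydroxyphenyl)methyl]-4-(4-hydroxy-2-methoxyphenyl)-6,8-dimethoxynaphthalene-2,7-diol | COc1cc(O)ccc1-c1c(Cc2ccc(O)c(O)c2)c(O)cc2c(OC)c(O)c(OC)cc12 | target

**Total step count:** 4. **Longest linear sequence:** 4 steps (2 → 4 → 6 → 9 → 10).

**Three steps most likely to fail**

Step 3 (the proposed new step). Risks are base hydrolysis of the lactone before oxidative addition, slow oxidative addition into an electron-rich aroyl ester, and protodeboronation of the ortho-methoxy boronic acid. The fallback uses known organometallic lactone opening; it sets out from 6 and comes back at 9. 4-Bromo-3-methoxyphenol is benzylated (BnBr, K2CO3, DMF, rt) to 4-(benzyloxy)-1-bromo-2-methoxybenzene F1. Bromine–lithium exchange (n-BuLi, THF, −78 °C) gives [4-(benzyloxy)-2-methoxyphenyl]lithium F2, which is added (1.05 equiv, −78 °C) to the lactone carbonyl of 6. The adduct opens to the lithium enolate of the hindered diaryl ketone 8, so a second addition is slow. KOH/MeOH at 60 °C then completes the aldol condensation to 9. This costs one extra step and cryogenic conditions.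

Step 2. Risks are oxidative dimerisation of the terminal alkyne, a slow C–H metalation next to a methoxy group, and oxidation of the electron-rich benzyl ethers by the cerium co-oxidant. The fallback replaces C–H activation with halogenation, cross-coupling and oxacyclisation; it sets out from 5 and comes back at 6. Electrophilic iodination (N-iodosuccinimide, cat. CF3CO2H, MeCN) at the position ortho and para to the two methoxy groups gives 4-(benzyloxy)-2-iodo-3,5-dimethoxybenzoic acid F3. Coupling with 4 under Pd(PPh3)4, ZnCl2 and Et3N in DMF at 100 °C gives 4-(benzyloxy)-2-{4-[3,4-bis(benzyloxy)phenyl]but-1-yn-1-yl}-3,5-dimethoxybenzoic acid F4. F4 cyclises in the same flask 6-endo-dig, carboxylate oxygen to the alkyl-bearing alkyne carbon, to give 6.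

Step 1. Risks are allene formation from attack through the α-carbon of the ambident Grignard and Wurtz dimerisation of the electron-rich benzyl chloride. The fallback uses a silyl-capped propargyl anion whose regiochemistry is fixed, followed by desilylation; it sets out from 1 and comes back at 4. 1-(Trimethylsilyl)propyne is lithiated (n-BuLi, THF, −78 °C) to [3-(trimethylsilyl)prop-2-yn-1-yl]lithium F5. F5 is alkylated by 1 at the propargylic carbon to give {4-[3,4-bis(benzyloxy)phenyl]but-1-yn-1-yl}trimethylsilane F6. K2CO3 in MeOH removes the silyl group to give 4.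

**Further compounds**
F1 | step 3 | 4-(benzyloxy)-1-bromo-2-methoxybenzene | COc1cc(OCc2ccccc2)ccc1Br
F2 | step 3 | [4-(benzyloxy)-2-methoxyphenyl]lithium | [Li]c1ccc(OCc2ccccc2)cc1OC
F3 | step 2 | 4-(benzyloxy)-2-iodo-3,5-dimethoxybenzoic acid | COc1cc(C(=O)O)c(I)c(OC)c1OCc1ccccc1
F4 | step 2 | 4-(benzyloxy)-2-{4-[3,4-bis(benzyloxy)phenyl]but-1-yn-1-yl}-3,5-dimethoxybenzoic acid | COc1cc(C(=O)O)c(C#CCCc2ccc(OCc3ccccc3)c(OCc3ccccc3)c2)c(OC)c1OCc1ccccc1
F5 | step 1 | [3-(trimethylsilyl)prop-2-yn-1-yl]lithium | [Li]CC#C[Si](C)(C)C
F6 | step 1 | {4-[3,4-bis(benzyloxy)phenyl]but-1-yn-1-yl}trimethylsilane | C[Si](C)(C)C#CCCc1ccc(OCc2ccccc2)c(OCc2ccccc2)c1
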